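## Retrosynthetic overview

- The target is a (3R,4R,5S,8R)-1,7-dioxaspiro[4.4]nonane-2,6-dione: ring B = O1–C2(=O)–C3–C4–C5, ring A = C5–C6(=O)–O7–C8–C9.
- Chiral-pool cut: ring B, with its O1–C5 bond, the C4 carbinol/carboxyl centre (R) and the C6 carboxyl carbon, is the γ-lactone of natural (2S,3R)-hydroxycitric acid (hibiscus acid). Only the C3 hydroxyl and the side chain at C5 are missing.
- Key disconnection: C5–C9 and O7–C6 of ring A, leading back to the C5 ester enolate of the 3-hydroxylated hibiscus diester and (R)-1,2-epoxydodec-11-ene (C8, C9 and the decenyl chain). One operation joins the two fragments at the fully substituted spiro carbon, sets C5 and closes ring A.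
- C3–OH is installed first by hydroxylation of the lactone enolate; its alkoxide then blocks enolisation at C3, so that C5–H is the only carbon acid left for the key step.
- Ring order: B (from the pool), then A (key step); the last step frees the C4 carboxylic acid. The epoxide comes from (R)-epichlorohydrin and a C9 Grignard reagent.

Key step: step 5

Assumption: hibiscus acid, the natural (2S,3R)-hydroxycitric acid γ-lactone of Hibiscus sabdariffa, is treated as a purchasable starting material; locants of 6–11 follow the oxolane ring (C2 = future spiro carbon, C3 = carbinol/carboxyl carbon, C4 = lactone α-carbon), those of 12 and 13 the spiro name.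

## Route

Step 1
Reactants: 1 (R)-epichlorohydrin; 2 9-bromonon-1-ene
Product: 4 (R)-1-chlorododec-11-en-2-ol, via non-8-en-1-ylmagnesium bromide 3 (not isolated)
Conditions: 2, Mg, THF, 40 °C; then 1, CuI (10 mol %), −40 to 0 °C; 1 M HCl work-up
Reagents that add atoms: none
Why: Copper-catalysed Grignard opening of the epoxide at its unsubstituted carbon (SN2) does not touch the C–O bond of the stereocentre, so 4 should keep the (R) configuration of 1.

Step 2
Reactants: 4 (R)-1-chlorododec-11-en-2-ol
Product: 5 (R)-2-(dec-9-en-1-yl)oxirane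
Conditions: NaOH (powdered), Et2O, rt
Reagents that add atoms: none
Why: Intramolecular Williamson etherification (3-exo-tet) of the chlorohydrin alkoxide onto CH2Cl; the stereocentre only carries the nucleophilic oxygen and stays (R).

Step 3
Reactants: 6 hibiscus acid, (2S,3R)-3-hydroxy-5-oxotetrahydrofuran-2,3-dicarboxylic acid
Product: 7 dimethyl (2S,3R)-3-hydroxy-5-oxotetrahydrofuran-2,3-dicarboxylate
Conditions: TMSCHN2, MeOH–toluene, 0 °C to rt
Reagents that add atoms: (trimethylsilyl)diazomethane, C[Si](C)(C)C=[N+]=[N-]
Why: Esterification of both carboxylic acids by the methyldiazonium ion formed from TMSCHN2 and MeOH; the lactone, the tertiary alcohol and both stereocentres are not involved.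

Step 4
Reactants: 7 dimethyl (2S,3R)-3-hydroxy-5-oxotetrahydrofuran-2,3-dicarboxylate
Product: 9 dimethyl (2S,3R,4R)-3,4-dihydroxy-5-oxotetrahydrofuran-2,3-dicarboxylate, via dipotassium alkoxide enolate 8 (not isolated)
Conditions: KHMDS (2.2 equiv), THF, −78 °C; 2-(phenylsulfonyl)-3-phenyloxaziridine, −78 °C; AcOH
Reagents that add atoms: 2-(phenylsulfonyl)-3-phenyloxaziridine, O=S(=O)(c1ccccc1)N1OC1c1ccccc1
Why: Enolate hydroxylation with an N-sulfonyloxaziridine on the alkoxide–lactone enolate dianion 8 (the lactone CH2 should be deprotonated in preference to the more hindered C2 methine, and the β-alkoxide prevents β-elimination as in Fráter–Seebach dianions); oxygen should be delivered to the face opposite both the C3 alkoxide and the cis C2 ester, giving the 3,4-trans diol, i.e. (4R).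

Step 5
Reactants: 9 dimethyl (2S,3R,4R)-3,4-dihydroxy-5-oxotetrahydrofuran-2,3-dicarboxylate; 5 (R)-2-(dec-9-en-1-yl)oxirane
Product: 12 methyl (3R,4R,5S,8R)-8-(dec-9-en-1-yl)-3,4-dihydroxy-2,6-dioxo-1,7-dioxaspiro[4.4]nonane-4-carboxylate, via trilithium alkoxide enolate 10 (not isolated), via ring-opened trialkoxide 11 (not isolated)
Conditions: LDA (3.3 equiv), THF, −78 to −40 °C; Et2AlCl (2.2 equiv), −78 °C; 5, −78 to 0 °C; 1 M HCl, rt
Reagents that add atoms: none
Why: LDA removes both hydroxyl protons and then the only C–H that can still be enolised, C2–H (C4–H is α to an alkoxide), giving the Fráter–Seebach-type β-alkoxide ester enolate 10, which should not β-eliminate; after Li/Al exchange this enolate opens epoxide 5 at its CH2 carbon by SN2, the closest known reaction type being the Et2AlCl-mediated ester enolate–epoxide opening used to make γ-lactones. The alkoxide 11 formed at the former epoxide CH closes ring A by 5-exo-trig acyl substitution on the C2 methyl ester (methanol leaves), in preference to the 6-exo alternative on the C3 ester, and the acidic work-up completes this lactonisation. The new quaternary spiro centre (C5 of 12) is controlled by the adjacent C3 stereocentre: the metal bridges the C3 alkoxide and the enolate oxygen on one face, and C–C bond formation on the other face (that of the C3 ester, where C2–H stood) keeps this six-membered chelate cis-fused to the flattened lactone, whereas attack from the alkoxide face would force it into a trans fusion; the aluminium alkoxide at C4 lies on the reacting face and can bind and deliver the epoxide. C8 of 12 is the unchanged stereocentre of 5, and C3 and C4 of 12 are not touched. The step needs C- over O-alkylation, enolisation at C2 and not at C4, and attack on the ester face; these rest on the carbon nucleophilicity of the aluminium enolate, on the alkoxide at C4 and on the chelate, and the facial selectivity is the main risk of the route.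

Step 6
Reactants: 12 methyl (3R,4R,5S,8R)-8-(dec-9-en-1-yl)-3,4-dihydroxy-2,6-dioxo-1,7-dioxaspiro[4.4]nonane-4-carboxylate
Product: 13 (3R,4R,5S,8R)-8-(dec-9-en-1-yl)-3,4-dihydroxy-2,6-dioxo-1,7-dioxaspiro[4.4]nonane-4-carboxylic acid
Conditions: LiI, EtOAc, reflux; then 1 M HCl
Reagents that add atoms: none
Why: Nucleophilic ester dealkylation (SN2 of iodide at the methyl carbon) should free the hindered tertiary acid without acyl substitution, so both γ-lactones, whose O-alkyl carbons are secondary and tertiary, the terminal alkene and all four stereocentres remain.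

## Compound list

1 | (R)-epichlorohydrin, (R)-2-(chloromethyl)oxirane | ClC[C@H]1CO1 | starting material
2 | 9-bromonon-1-ene | C=CCCCCCCCBr | starting material
3 | non-8-en-1-ylmagnesium bromide | C=CCCCCCCC[Mg]Br | intermediate (not isolated)
4 | (R)-1-chlorododec-11-en-2-ol | ClC[C@H](O)CCCCCCCCC=C | intermediate
5 | (R)-2-(dec-9-en-1-yl)oxirane [(R)-1,2-epoxydodec-11-ene] | C=CCCCCCCCC[C@@H]1CO1 | intermediate
6 | hibiscus acid, (2S,3R)-3-hydroxy-5-oxotetrahydrofuran-2,3-dicarboxylic acid | O=C(O)[C@H]1OC(=O)C[C@]1(O)C(=O)O | starting material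
7 | dimethyl (2S,3R)-3-hydroxy-5-oxotetrahydrofuran-2,3-dicarboxylate | COC(=O)[C@H]1OC(=O)C[C@]1(O)C(=O)OC | intermediate
8 | dipotassium C3-alkoxide / C4–C5 lactone enolate of 7 | COC(=O)[C@H]1OC([O-])=C[C@]1([O-])C(=O)OC.[K+].[K+] | intermediate (not isolated)
9 | dimethyl (2S,3R,4R)-3,4-dihydroxy-5-oxotetrahydrofuran-2,3-dicarboxylate | COC(=O)[C@H]1OC(=O)[C@H](O)[C@]1(O)C(=O)OC | intermediate
10 | trilithium C3,C4-dialkoxide / C2 ester enolate of 9 (partly aluminium-bound after Et2AlCl) | COC([O-])=C1OC(=O)[C@H]([O-])[C@]1([O-])C(=O)OC.[Li+].[Li+].[Li+] | intermediate (not isolated)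
11 | trialkoxide of dimethyl (2S,3R,4R)-3,4-dihydroxy-2-[(2R)-2-hydroxydodec-11-en-1-yl]-5-oxotetrahydrofuran-2,3-dicarboxylate (written as the lithium salt) | C=CCCCCCCCC[C@@H]([O-])C[C@@]1(OC(=O)[C@H]([O-])[C@]1([O-])C(=O)OC)C(=O)OC.[Li+].[Li+].[Li+] | intermediate (not isolated)
12 | methyl (3R,4R,5S,8R)-8-(dec-9-en-1-yl)-3,4-dihydroxy-2,6-dioxo-1,7-dioxaspiro[4.4]nonane-4-carboxylate | C=CCCCCCCCC[C@@H]1C[C@@]2(OC(=O)[C@H](O)[C@]2(O)C(=O)OC)C(=O)O1 | intermediate
13 | (3R,4R,5S,8R)-8-(dec-9-en-1-yl)-3,4-dihydroxy-2,6-dioxo-1,7-dioxaspiro[4.4]nonane-4-carboxylic acid | C=CCCCCCCCC[C@@H]1C[C@@]2(OC(=O)[C@H](O)[C@]2(O)C(=O)O)C(=O)O1 | target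

## Step count and risks

Total step count: 6. Longest linear sequence: 4 steps (6 → 7 → 9 → 12 → 13; steps 3, 4, 5, 6).

**Step 5 (key step).** The hindered, aggregated polyanion may open the epoxide only slowly, and C–C bond formation may occur on the face of the C3 alkoxide, so that the spiro centre forms with poor or reversed facial selectivity. The fallback replaces the metal chelate by a covalent template (self-regeneration of the stereocentre through a dioxanone enolate) and sets out from 7. Selective saponification of the less hindered, α-acyloxy-activated C2 ester (LiOH, THF–H2O, 0 °C; acidification relactonises) should give (2S,3R)-3-hydroxy-3-(methoxycarbonyl)-5-oxotetrahydrofuran-2-carboxylic acid F1. Hydroxylation of its carboxylate–alkoxide–lactone enolate trianion (KHMDS, then the oxaziridine of step 4) should give (2S,3R,4R)-3,4-dihydroxy-3-(methoxycarbonyl)-5-oxotetrahydrofuran-2-carboxylic acid F2. 2-Methoxypropene with PPTS (CH2Cl2, anhydrous) should tie the C2 carboxyl and the cis C3 hydroxyl into the cis-fused 2,2-dimethyl-1,3-dioxan-4-one acetonide of F2, F3. In the dianion of F3 (LDA, 2.2 equiv, −78 °C; BF3·OEt2; 5) the tether excludes a trans ring fusion, so the epoxide carbon can only be attached on the face of the C3 ester. The new alkoxide then opens the dioxanone at its acyl carbon, acetone is expelled, and the route is rejoined at 12.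

**Step 4.** The enolate oxidation may proceed with low facial selectivity, or with partial enolisation at the C2 methine, giving a mixture of C4 epimers. The fallback is a stereoconvergent oxidation and directed reduction, setting out from 7. The hydroxylation is run without regard to selectivity, giving 9 together with its epimer dimethyl (2S,3R,4S)-3,4-dihydroxy-5-oxotetrahydrofuran-2,3-dicarboxylate F4. The mixture is oxidised (Dess–Martin periodinane, CH2Cl2) to the single keto lactone dimethyl (2S,3S)-3-hydroxy-4,5-dioxotetrahydrofuran-2,3-dicarboxylate F5. Hydride delivery from boron bound to the C3 hydroxyl (Me4NBH(OAc)3, MeCN–AcOH, −20 °C) should place the new hydrogen cis to that hydroxyl and so give the 3,4-trans diol 9, where the route is rejoined.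

**Step 6.** Dealkylation at the hindered, hydroxyl-flanked ester may be slow, and prolonged heating may let iodide or the carboxylate attack the lactones. The fallback uses acid-labile esters in place of a nucleophilic dealkylation and sets out from 6. tert-Butyl 2,2,2-trichloroacetimidate (CH2Cl2, rt) should give di-tert-butyl (2S,3R)-3-hydroxy-5-oxotetrahydrofuran-2,3-dicarboxylate F6. The conditions of step 4 should give di-tert-butyl (2S,3R,4R)-3,4-dihydroxy-5-oxotetrahydrofuran-2,3-dicarboxylate F7. The conditions of step 5 should give di-tert-butyl (2S,3R,4R)-3,4-dihydroxy-2-[(2R)-2-hydroxydodec-11-en-1-yl]-5-oxotetrahydrofuran-2,3-dicarboxylate F8, in which the tert-butyl ester is not expected to lactonise in the flask. TFA in CH2Cl2 then cleaves both tert-butyl esters, the freed C2 acid closes ring A with the side-chain hydroxyl (the only γ-lactone open to it while ring B is intact), and the route is rejoined at 13.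

Further compounds
F1 | step 5 | (2S,3R)-3-hydroxy-3-(methoxycarbonyl)-5-oxotetrahydrofuran-2-carboxylic acid | O=C(O)[C@H]1OC(=O)C[C@]1(O)C(=O)OC
F2 | step 5 | (2S,3R,4R)-3,4-dihydroxy-3-(methoxycarbonyl)-5-oxotetrahydrofuran-2-carboxylic acid | O=C(O)[C@H]1OC(=O)[C@H](O)[C@]1(O)C(=O)OC
F3 | step 5 | acetonide of F2: 2,2-dimethyl-1,3-dioxan-4-one joining the C2 carboxyl and the C3 oxygen, cis-fused to the hydroxy lactone, methyl ester at the ring-fusion carbon | CC1(C)OC(=O)[C@H]2OC(=O)[C@H](O)[C@]2(O1)C(=O)OC
F4 | step 4 | dimethyl (2S,3R,4S)-3,4-dihydroxy-5-oxotetrahydrofuran-2,3-dicarboxylate | COC(=O)[C@H]1OC(=O)[C@@H](O)[C@]1(O)C(=O)OC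
F5 | step 4 | dimethyl (2S,3S)-3-hydroxy-4,5-dioxotetrahydrofuran-2,3-dicarboxylate | COC(=O)[C@H]1OC(=O)C(=O)[C@]1(O)C(=O)OC
F6 | step 6 | di-tert-butyl (2S,3R)-3-hydroxy-5-oxotetrahydrofuran-2,3-dicarboxylate | CC(C)(C)OC(=O)[C@H]1OC(=O)C[C@]1(O)C(=O)OC(C)(C)C
F7 | step 6 | di-tert-butyl (2S,3R,4R)-3,4-dihydroxy-5-oxotetrahydrofuran-2,3-dicarboxylate | CC(C)(C)OC(=O)[C@H]1OC(=O)[C@H](O)[C@]1(O)C(=O)OC(C)(C)C
F8 | step 6 | di-tert-butyl (2S,3R,4R)-3,4-dihydroxy-2-[(2R)-2-hydroxydodec-11-en-1-yl]-5-oxotetrahydrofuran-2,3-dicarboxylate | C=CCCCCCCCC[C@@H](O)C[C@@]1(OC(=O)[C@H](O)[C@]1(O)C(=O)OC(C)(C)C)C(=O)OC(C)(C)C
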